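The ratio I carry through this flask is the time a target molecule has had since it was made over its first-phase lifetime.

starting material 0.10 M; reagent in the second phase 0.400 M; protic impurity 0.100 M; time 5.0 min; volume of the second phase over the first 1.0

    target → decomposed product (k1 = 0.00534 s⁻¹)
    starting material + protic impurity → quenched substrate (k2 = 0.0639 M⁻¹ s⁻¹)
    reagent in the reaction phase ⇌ reagent in the second phase, rate k3*([reagent in the reaction phase] - [reagent in the second phase]/K3) per volume of the first phase (K3 = 0.81, k3 = 0.00583 s⁻¹)
    starting material + reagent in the reaction phase → target (k4 = 6.30 M⁻¹ s⁻¹)
    reagent in the reaction phase → decomposed reagent (k5 = 0.0474 s⁻¹)
    target ⇌ product in the second phase, rate k6*([target] - [product in the second phase]/K6) per volume of the first phase (K6 = 29.2, k6 = 0.00385 s⁻¹)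

1. target and product in the second phase together at 5.0 min, in percent of the starting material charged
2. part of the starting material charged that has reacted at 5.0 min

- target is meant together with its product in the second phase
- in the second phase: reagent in the second phase, product in the second phase; everything else is in the first
- charges count per volume of the first phase; a concentration in a rate is the amount of a species over the volume of its own phase; every rate counts per litre of the first phase
- run time (flask): 5.0 min

- I start with the main step. At the start, reagent enters the reaction phase at 0.00288 M s⁻¹, which is the transfer coefficient times c(reagent in the second phase) over the partition ratio. At the start the starting material takes nearly all of it. The starting material charged equals 34.7 s of this feed, so with the feed held at its starting value I reckon the reacted part at the asked time as 100%.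
- Next I add the protic impurity. At its charged concentration it quenches starting material with a pseudo-first-order constant of 0.00639 s⁻¹. If starting material falls in a straight line over that feed time, I reckon the quenched share as 11.1%, which leaves 88.9% of the charge to become target.
- Then I add the losses of target. One over the sum of its decomposition constant and transfer coefficient is 1.81 min, the first-phase lifetime of target: the mean time a target molecule stays in the first phase before it decomposes or passes over. With a partition ratio of 29.2 I neglect the return, so 41.9% of what leaves the first phase reaches the second phase.
- Now I count lifetimes. Target born at the midpoint of the feed time has 2.60 lifetimes until the reading, so I reckon 7.45% of it still in the first phase. The surviving share, both phases together, is 46.2% of the target formed, and I commit to 41.1% of the starting material charged for target and product in the second phase together.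
- The forecast gives 41% for target and product in the second phase together and 99.9% for the reacted part. It says “about 40% of the target formed survives”, where I reckon 46.2%.
- This flask gives 40.1% for target and product in the second phase together and 100% for the reacted part. My count puts 6.62% of the charge in the first phase as target at the asked time, and this flask holds 7.25% there. The neighbour flask is the same flask read at 2.0 min, which is 0.943 lifetimes after the midpoint. There I reckon 38.9% of the target formed still in the first phase, a surviving share of 64.5%, and 57.3% of the charge for target and product in the second phase together. That neighbour flask holds 57.3% of target, all its forms counted, with 21.2% as product in the second phase.

The numbers come from no measurement, and the outcome is calculated.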